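Remark: abietane numbering (C1 to C20; rings A, B, C) is used for every compound, including the ring-enlarged intermediates in which C1 is bonded to C20 instead of C10. α and β refer to the usual abietane drawing; the target is 5α-H, 10β-CH2O, 4β-carbonyl, which is (4S,5R,10R).

## Analysis of the target

The target 33 is an abietane 19,20-olide. It has a fully substituted aromatic ring C (11-OH, 12-OMe, 13-isopropyl, 14-OH), ring B with the C7 aryl ketone, a cyclohexane ring A, and a six-membered lactone bridging C4 and C10 through C19(=O)–O–C20. There are three contiguous stereocentres, C4 (S), C5 (R) and C10 (R), two of them quaternary. Rings A and B are trans-fused, and the C19 carbonyl and C20 are both β and 1,3-diaxial, the only arrangement in which the lactone can close. The sensitive groups are the 11,14-hydroquinone (air-oxidised to the quinone, so it is unveiled last), the electron-rich arene (easily oxidised, and easily ionised at benzylic positions) and the lactone toward strong base. The hard part is the benzylic quaternary C10 carrying an oxidised one-carbon substituent, flanked by the C5 methine and the quaternary C4, on an arene with no free position. The strategy rests on this C10: a quaternary benzylic carbon bearing C20 at the aldehyde level is what remains when C1 shifts from C20 to a C10 benzylic cation generated from a C10–C20 epoxide. Ring A can therefore be made as a seven-membered ring that contains C20 and then contracted.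

## Retrosynthetic reasoning

Oxidation-state adjustments (33 to 30). The hydroquinone 33 is traced to the quinone 32, and 32 to the trimethyl ether 31 by oxidative demethylation. The 11,12,14-trimethoxy pattern opens to the 11,14-para-quinone and keeps the 12-methoxy group. The C7 ketone of 31 is traced to the methylene of 30. C7 is the only benzylic methylene and lies para to the C12 methoxy group. Introducing it late keeps a carbonyl out of ring B during the enolate steps and during the cationic key step, where it would destabilise a C10 cation.

Lactone C20–O bond (30 to 28). Cutting the lactone gives the hydroxy ester 29, which comes from the aldehyde 28 by hydride reduction. C20 and the C19 ester are 1,3-diaxial, so the lactone closes without a protecting group on either partner.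

C1–C10 bond, the key disconnection (28 to 27). The C1–C10 bond is cut and C1 is reconnected to C20, which enlarges ring A to a cycloheptane carrying a C10–C20 epoxide (27). This replaces the construction of a benzylic quaternary centre by the epoxidation of a trisubstituted alkene and delivers C20 at the aldehyde level. The forward step has to ionise the epoxide at C10 only, shift C1 and not the C20 hydrogen, and invert C10.

Epoxide (27 to 26). The epoxide oxygen must sit on the β face of the C10=C20 alkene of 26, anti to H5, because inversion at C10 then places C20 β. This face is set by catalyst control (Shi epoxidation).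

C4–C18 bond (26 to 23 and 24). The quaternary C4 is traced to the ester enolate 25 of the bicyclic ester 23 and iodomethane 24. Inside the bicycle the electrophile is expected to enter anti to C6, so the group introduced last has to be the methyl group. For that reason the ring is closed first and C18 added afterwards.

Seven-membered ring (23 to 22, 19 and 18). The C10=C20 alkene of 23 is cut by retro-metathesis to the diene 22. The pentenyl chain of 22 comes from the ester 19 and 5-bromopent-1-ene 20 (C3–C4 bond), and the C10 methylene of 19 from the ketone 18.

Ring B and C5 (18 to 16, 14, 11 and 8). The C9–C10 bond of 18 is cut by retro-Friedel–Crafts acylation to the acid 16; C9 is the only free arene position. C5 is then the α-carbon of a carboxylic acid, and the C4–C5 bond is made by auxiliary-controlled alkylation of the imide 11 with methyl bromoacetate 12, via 14. An oxidative union of two enolates at the ketone stage would leave C5 weakly controlled and could not give a quaternary C4, so the absolute configuration is fixed here, before ring B exists. The imide 11 comes from the acid 8 and the auxiliary 9.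

Arene side chain and isopropyl group (8 to 1). The acid 8 is traced through the keto acid 7 to the arene 5 and succinic anhydride 6 (C7–C8 bond, Friedel–Crafts). The isopropyl group of 5 is traced through the carbinol 4 to 1,2,4-trimethoxybenzene 1 and acetone 2, by metalation of the position flanked by two methoxy groups.

## Alternatives that were turned down

Alternative 1: Ring A is cut at C3–C4 by a retro-Ireland–Claisen step. The carbocycle becomes the six-membered lactone A1, in which the C19 carbonyl is joined through oxygen to C1, C1 carries a vinyl group (the future C2 and C3) and C20 is a benzyl ether. Forward, enolisation, silylation and [3,3] shift of A1 would form C3–C4, break C1–O and give the cyclohexene acid A2 with the quaternary C4 in place.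
- For it: the ketene acetal geometry is fixed by the lactone ring, so the C4 configuration follows directly from that of C1. On this point it is stronger than the chosen route, which sets C4 by an intermolecular enolate methylation.
- Against it: the rearrangement does not touch C10. A1 already needs the benzylic quaternary C10 with a protected C20 oxygen, and a stereodefined vinyl carbinol at the neopentyl C1 beside it. Contracting a six-membered lactone needs a boat transition state with the vinyl group axial. A2 still needs alkene hydrogenation, debenzylation and lactonisation.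
- In its place the chosen strategy creates C10, its configuration and the C20 oxidation level in one stereospecific step from an alkene, with no protecting group on C20.

Alternative 2: Rings B and C are cut together at C8–C9 and C11–C12 by a retro-cycloaddition. Ring C becomes a 3-methoxy-2-pyrone whose C6 acyl chain is the C7 ketone, tethered to an alkynylboronate on C10 (A3). Forward, intramolecular Diels–Alder reaction of A3 and decarboxylative aromatisation would give the tetracyclic arylboronate A4, with the C7 ketone, the 12-methoxy group, the lactone and a boron handle for the C11 oxygen.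
- For it: it is convergent, the tether dictates the regiochemistry, and the C7 ketone is present from the start, so no late benzylic oxidation is needed. Here it is stronger than the chosen route.
- Against it: the key step builds no stereocentre. A3 must already contain ring A, the lactone and all three stereocentres, including the alkynyl-substituted quaternary C10. A4 still lacks the C13 isopropyl group and the C14 oxygen, so two further substitutions on a crowded arene would follow.
- In its place the chosen strategy starts from an arene that carries all four ring C substituents after one lithiation, and spends its key step on C10.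

Alternative 3: Ring B is cut at C7–C8 and C9–C10 by a retro-Diels–Alder step into the vinylcyclohexene A5 (ring A with a tetrasubstituted C5=C10 alkene, C20 as silyl ether, C19 as tert-butyl ester) and the methoxy isopropyl benzoquinone A6. Forward, cycloaddition at the unsubstituted edge of A6 and enolisation of the adduct would give the hydroquinone A7, with C10 quaternary and a C5=C6 alkene.
- For it: it is the most convergent plan, and ring C arrives with the 11,14-dioxygenation, the methoxy and the isopropyl group already in place. The chosen route reaches that pattern only by a late oxidative demethylation, so this is a clear advantage.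
- Against it: the bond to C10 must form at the fully substituted terminus of a hindered diene. The orientation of A6 (methoxy at C12 or C13) rests only on the weak bias of its substituents, and the face of A5 is differentiated only by the C4 substituents. A7 still needs stereoselective reduction of C5=C6 to the 5α-H, C7 oxidation, two deprotections and lactonisation.
- In its place the chosen strategy links C5 and C10 stereospecifically (the epoxide face becomes the C10 configuration) and has no regiochemical question on ring C.

Key step: step 14

## Route

Step 1
Reactants: 1 1,2,4-trimethoxybenzene; 2 acetone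
Product: 4 2-(2,3,6-trimethoxyphenyl)propan-2-ol, via (2,3,6-trimethoxyphenyl)lithium 3 (not isolated)
Conditions: n-BuLi, THF, 0 °C to rt; acetone, −78 °C to rt; H2O
Reagents that add atoms: none
Why: Directed ortho-metalation: the C–H flanked by two methoxy groups is the most acidic and best coordinated site, and the aryllithium adds to acetone. This places the future isopropyl carbon between the C12 and C14 oxygens.

Step 2
Reactants: 4 2-(2,3,6-trimethoxyphenyl)propan-2-ol
Product: 5 2-isopropyl-1,3,4-trimethoxybenzene
Conditions: Et3SiH, CF3CO2H, CH2Cl2, 0 °C to rt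
Reagents that add atoms: none
Why: Ionic hydrogenation: the tertiary benzylic alcohol ionises in acid and the cation (or the styrene formed from it and reprotonated) takes hydride from the silane.

Step 3
Reactants: 5 2-isopropyl-1,3,4-trimethoxybenzene; 6 succinic anhydride
Product: 7 4-(3-isopropyl-2,4,5-trimethoxyphenyl)-4-oxobutanoic acid
Conditions: AlCl3, CH2Cl2/MeNO2, 0 °C
Reagents that add atoms: none
Why: Friedel–Crafts acylation at C6 of 5, ortho to the 1-methoxy and para to the 3-methoxy group, the same orientation as in acylations of 1,2,4-trimethoxybenzene; the other free position is para only to the alkyl group. Low temperature limits demethylation of the methoxy group ortho to the new ketone.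

Step 4
Reactants: 7 4-(3-isopropyl-2,4,5-trimethoxyphenyl)-4-oxobutanoic acid
Product: 8 4-(3-isopropyl-2,4,5-trimethoxyphenyl)butanoic acid
Conditions: Et3SiH, CF3CO2H, rt to 50 °C
Reagents that add atoms: none
Why: Ionic hydrogenation of an aryl ketone: the ortho- and para-methoxy groups stabilise the benzylic cation, which is reduced twice by the silane to the methylene (the future C7).

Step 5
Reactants: 8 4-(3-isopropyl-2,4,5-trimethoxyphenyl)butanoic acid; 9 (R)-4-benzyloxazolidin-2-one
Product: 11 (R)-4-benzyl-3-[4-(3-isopropyl-2,4,5-trimethoxyphenyl)butanoyl]oxazolidin-2-one, via 4-(3-isopropyl-2,4,5-trimethoxyphenyl)butanoic pivalic anhydride 10 (not isolated)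
Conditions: t-BuCOCl, Et3N, THF, −20 °C; 9, LiCl, rt
Reagents that add atoms: none
Why: N-acylation of the auxiliary through the mixed pivalic anhydride; the oxazolidinone attacks the less hindered carbonyl.

Step 6
Reactants: 11 (R)-4-benzyl-3-[4-(3-isopropyl-2,4,5-trimethoxyphenyl)butanoyl]oxazolidin-2-one; 12 methyl bromoacetate
Product: 14 methyl (3S)-3-[(4R)-4-benzyl-2-oxooxazolidine-3-carbonyl]-5-(3-isopropyl-2,4,5-trimethoxyphenyl)pentanoate, via sodium (Z)-enolate of the acyloxazolidinone 13 (not isolated)
Conditions: NaN(SiMe3)2, THF, −78 °C; BrCH2CO2Me, −78 to −30 °C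
Reagents that add atoms: none
Why: Evans alkylation: the chelated (Z)-enolate is alkylated on the face opposite the benzyl group of the (R)-auxiliary. This forms the C4–C5 bond and sets C5 as (S) in 14, the configuration that becomes the 5α-H of the target.

Step 7
Reactants: 14 methyl (3S)-3-[(4R)-4-benzyl-2-oxooxazolidine-3-carbonyl]-5-(3-isopropyl-2,4,5-trimethoxyphenyl)pentanoate
Product: 16 (2S)-4-(3-isopropyl-2,4,5-trimethoxyphenyl)-2-(2-methoxy-2-oxoethyl)butanoic acid, via (2S)-4-(3-isopropyl-2,4,5-trimethoxyphenyl)-2-(2-methoxy-2-oxoethyl)butaneperoxoic acid 15 (not isolated)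
Conditions: LiOH, H2O2, THF/H2O, 0 °C; Na2SO3; HCl to pH 2
Reagents that add atoms: hydrogen peroxide (as LiOOH), OO
Why: Hydroperoxide cleavage of the auxiliary: the hydroperoxide anion attacks the exocyclic imide carbonyl much faster than the methyl ester or the ring carbamate, and sulfite reduces the peracid to the acid.

Step 8
Reactants: 16 (2S)-4-(3-isopropyl-2,4,5-trimethoxyphenyl)-2-(2-methoxy-2-oxoethyl)butanoic acid
Product: 18 methyl 2-[(2S)-6-isopropyl-5,7,8-trimethoxy-1-oxo-1,2,3,4-tetrahydronaphthalen-2-yl]acetate, via mixed trifluoroacetic anhydride of the acid 17 (not isolated)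
Conditions: (CF3CO)2O, CH2Cl2, 0 °C to rt
Reagents that add atoms: none
Why: Intramolecular Friedel–Crafts acylation closes ring B at C9, the only free arene position, activated by the C11 methoxy group. No base is present, so the C5 configuration should be retained.

Step 9
Reactants: 18 methyl 2-[(2S)-6-isopropyl-5,7,8-trimethoxy-1-oxo-1,2,3,4-tetrahydronaphthalen-2-yl]acetate
Product: 19 methyl 2-[(2S)-6-isopropyl-5,7,8-trimethoxy-1-methylene-1,2,3,4-tetrahydronaphthalen-2-yl]acetate
Conditions: Zn, CH2Br2, TiCl4, THF/CH2Cl2, 0 °C to rt
Reagents that add atoms: dibromomethane, BrCBr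
Why: Takai–Lombardo methylenation: the non-basic titanium methylene reagent converts the hindered, enolisable aryl ketone to the exocyclic alkene without epimerising C5 and leaves the methyl ester untouched.

Step 10
Reactants: 19 methyl 2-[(2S)-6-isopropyl-5,7,8-trimethoxy-1-methylene-1,2,3,4-tetrahydronaphthalen-2-yl]acetate; 20 5-bromopent-1-ene
Product: 22 methyl 2-[(2S)-6-isopropyl-5,7,8-trimethoxy-1-methylene-1,2,3,4-tetrahydronaphthalen-2-yl]hept-6-enoate (both C4 epimers), via lithium ester enolate 21 (not isolated)
Conditions: LiN(i-Pr)2, THF, −78 °C; 20, DMPU, −78 to −20 °C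
Reagents that add atoms: none
Why: Ester enolate alkylation with a primary bromide; the ester α-CH2 is far more acidic than the allylic C5–H. The new C4 centre need not be controlled because it is enolised again in step 12.

Step 11
Reactants: 22 methyl 2-[(2S)-6-isopropyl-5,7,8-trimethoxy-1-methylene-1,2,3,4-tetrahydronaphthalen-2-yl]hept-6-enoate (both C4 epimers)
Product: 23 methyl 11,12,14-trimethoxy-18-nor-1(10→20)-abeo-abieta-8,11,13,10(20)-tetraen-19-oate (5α-H; both C4 epimers)
Conditions: second-generation Grubbs catalyst RuCl2(=CHPh)(PCy3)(H2IMes) (5 mol%), 1,4-benzoquinone (10 mol%), PhMe, 80 °C, 0.002 M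
Reagents that add atoms: none
Why: Ring-closing metathesis: the catalyst loads at the terminal alkene and closes onto the C10 methylene, releasing ethylene and giving the trisubstituted styrene-type cycloheptene. High dilution favours the seven-membered ring, and benzoquinone suppresses ruthenium hydride alkene migration.

Step 12
Reactants: 23 methyl 11,12,14-trimethoxy-18-nor-1(10→20)-abeo-abieta-8,11,13,10(20)-tetraen-19-oate (5α-H; both C4 epimers); 24 iodomethane
Product: 26 methyl 11,12,14-trimethoxy-1(10→20)-abeo-abieta-8,11,13,10(20)-tetraen-19-oate (4α-methyl; 4β-ester; 5α-H), via lithium enolate of the cycloheptene ester 25 (not isolated)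
Conditions: LiN(i-Pr)2, THF, −78 °C; MeI, −78 to 0 °C
Reagents that add atoms: none
Why: Alkylation of a lithium ester enolate: both C4 epimers of 23 converge on one planar enolate. Allylic strain places the C6 methylene of ring B over one face, so iodomethane should enter on the face that carries H5, giving the 4α-methyl, 4β-ester (4S) centre.

Step 13
Reactants: 26 methyl 11,12,14-trimethoxy-1(10→20)-abeo-abieta-8,11,13,10(20)-tetraen-19-oate
Product: 27 methyl 10β,20-epoxy-11,12,14-trimethoxy-1(10→20)-abeo-abieta-8,11,13-trien-19-oate ((10R,20R) epoxide)
Conditions: 1,2:4,5-di-O-isopropylidene-β-D-erythro-2,3-hexodiulo-2,6-pyranose (30 mol%), KHSO5, K2CO3, Bu4NHSO4, MeCN/CH2(OMe)2/aqueous borate buffer pH 10.5, 0 °C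
Reagents that add atoms: potassium peroxymonosulfate, [K+].[O-]S(=O)(=O)OO
Why: Shi epoxidation: the dioxirane formed from the ketone transfers oxygen through a spiro transition state. For 1-arylcycloalkenes the D-fructose-derived ketone gives the (R,R) epoxide, here the (10R,20R) isomer with oxygen on the β face, anti to H5. The buffered basic medium protects the acid-labile benzylic epoxide.

Step 14
Reactants: 27 methyl 10β,20-epoxy-11,12,14-trimethoxy-1(10→20)-abeo-abieta-8,11,13-trien-19-oate
Product: 28 methyl 11,12,14-trimethoxy-20-oxoabieta-8,11,13-trien-19-oate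
Conditions: MeAl(OAr)2 (Ar = 4-bromo-2,6-di-tert-butylphenyl; 2 equiv), CH2Cl2, −78 °C
Reagents that add atoms: none
Why: The oxophilic aluminium binds the epoxide oxygen and the C10–O bond ionises, because C10 is tertiary and benzylic to an arene whose C11 methoxy group stabilises the developing cation, whereas C20 is only secondary and keeps its oxygen. As C10–O lengthens, the C20–C1 ring bond swings into the back lobe at C10 and migrates while the aluminium alkoxide on C20 collapses to the carbonyl; this is a Meinwald (semipinacol) rearrangement, and the closest known reaction type is the Lewis acid ring contraction of 1-arylcycloalkene oxides to 1-arylcycloalkanecarbaldehydes. Ring A is closed not by an end-on cyclisation but by contraction of the seven-membered ring through a suprafacial 1,2-alkyl shift with a three-centre transition state. The only new stereocentre is C10: C1 enters anti to the departing oxygen, so the β-epoxide gives inversion, with C1 on the α face and the formyl carbon C20 on the β face, cis to the C19 ester and trans to H5. The selectivity needed is migration of C1 over the C20 hydrogen, which would give the seven-membered C20 ketone. The two 2,6-di-tert-butylphenoxide ligands should make the aluminium-bound oxygen rotate away from the C11-methoxy arene and toward C5, the rotation that aligns C20–C1 and not C20–H with the empty orbital. Low temperature and a non-polar solvent keep the shift close to concerted, and the C19 ester lies on the same face as the leaving oxygen, so it cannot reach the back lobe of C10 to intercept the cation.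

Step 15
Reactants: 28 methyl 11,12,14-trimethoxy-20-oxoabieta-8,11,13-trien-19-oate
Product: 30 11,12,14-trimethoxyabieta-8,11,13-trien-19,20-olide, via methyl 20-hydroxy-11,12,14-trimethoxyabieta-8,11,13-trien-19-oate 29 (not isolated)
Conditions: NaBH4, MeOH, 0 °C; then p-toluenesulfonic acid (cat.), PhMe, 60 °C
Reagents that add atoms: none
Why: Hydride reduction of the neopentyl aldehyde, then lactonisation: the C20 hydroxyl is 1,3-diaxial to the C19 methyl ester and displaces methanol to close the six-membered lactone. No stereocentre is touched.

Step 16
Reactants: 30 11,12,14-trimethoxyabieta-8,11,13-trien-19,20-olide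
Product: 31 11,12,14-trimethoxy-7-oxoabieta-8,11,13-trien-19,20-olide
Conditions: CrO3, AcOH/H2O, rt
Reagents that add atoms: chromium trioxide, O=[Cr](=O)=O
Why: Benzylic oxidation at C7, the only benzylic methylene (C10 is quaternary) and para to the C12 methoxy group. The isopropyl methine is held in the arene plane by its two ortho methoxy groups and should be much less reactive.

Step 17
Reactants: 31 11,12,14-trimethoxy-7-oxoabieta-8,11,13-trien-19,20-olide
Product: 32 12-methoxy-7,11,14-trioxoabieta-8,12-dien-19,20-olide
Conditions: (NH4)2Ce(NO3)6, MeCN/H2O, 0 °C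
Reagents that add atoms: water, O
Why: Oxidative demethylation: the arene radical cation is attacked by water at the para-related C11 and C14 methoxy carbons and loses two molecules of methanol, giving the para-quinone and leaving the C12 methoxy group as a vinylogous ester.

Step 18
Reactants: 32 12-methoxy-7,11,14-trioxoabieta-8,12-dien-19,20-olide
Product: 33 11,14-dihydroxy-12-methoxy-7-oxoabieta-8,11,13-trien-19,20-olide (target)
Conditions: Na2S2O4, EtOAc/H2O, rt, under argon
Reagents that add atoms: none
Why: Dithionite reduction of the quinone to the hydroquinone; the aryl ketone and lactone are inert, and exclusion of air prevents reoxidation.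

## Compound list

1 | 1,2,4-trimethoxybenzene | COc1ccc(OC)c(OC)c1 | starting material
2 | acetone | CC(C)=O | starting material
3 | (2,3,6-trimethoxyphenyl)lithium | [Li]c1c(OC)ccc(OC)c1OC | intermediate
4 | 2-(2,3,6-trimethoxyphenyl)propan-2-ol | CC(C)(O)c1c(OC)ccc(OC)c1OC | intermediate
5 | 2-isopropyl-1,3,4-trimethoxybenzene | CC(C)c1c(OC)ccc(OC)c1OC | intermediate
6 | succinic anhydride | O=C1CCC(=O)O1 | starting material
7 | 4-(3-isopropyl-2,4,5-trimethoxyphenyl)-4-oxobutanoic acid | COc1cc(C(=O)CCC(=O)O)c(OC)c(C(C)C)c1OC | intermediate
8 | 4-(3-isopropyl-2,4,5-trimethoxyphenyl)butanoic acid | COc1cc(CCCC(=O)O)c(OC)c(C(C)C)c1OC | intermediate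
9 | (R)-4-benzyloxazolidin-2-one | O=C1OC[C@@H](Cc2ccccc2)N1 | starting material
10 | 4-(3-isopropyl-2,4,5-trimethoxyphenyl)butanoic pivalic anhydride | COc1cc(CCCC(=O)OC(=O)C(C)(C)C)c(OC)c(C(C)C)c1OC | intermediate
11 | (R)-4-benzyl-3-[4-(3-isopropyl-2,4,5-trimethoxyphenyl)butanoyl]oxazolidin-2-one | COc1cc(CCCC(=O)N2[C@H](Cc3ccccc3)COC2=O)c(OC)c(C(C)C)c1OC | intermediate
12 | methyl bromoacetate | COC(=O)CBr | starting material
13 | sodium (Z)-enolate of the acyloxazolidinone 11 | COc1cc(CC/C=C(\[O-])N2[C@H](Cc3ccccc3)COC2=O)c(OC)c(C(C)C)c1OC.[Na+] | intermediate
14 | methyl (3S)-3-[(4R)-4-benzyl-2-oxooxazolidine-3-carbonyl]-5-(3-isopropyl-2,4,5-trimethoxyphenyl)pentanoate | COc1cc(CC[C@@H](CC(=O)OC)C(=O)N2[C@H](Cc3ccccc3)COC2=O)c(OC)c(C(C)C)c1OC | intermediate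
15 | (2S)-4-(3-isopropyl-2,4,5-trimethoxyphenyl)-2-(2-methoxy-2-oxoethyl)butaneperoxoic acid | COc1cc(CC[C@@H](CC(=O)OC)C(=O)OO)c(OC)c(C(C)C)c1OC | intermediate
16 | (2S)-4-(3-isopropyl-2,4,5-trimethoxyphenyl)-2-(2-methoxy-2-oxoethyl)butanoic acid | COc1cc(CC[C@@H](CC(=O)OC)C(=O)O)c(OC)c(C(C)C)c1OC | intermediate
17 | mixed trifluoroacetic anhydride of acid 16 | COc1cc(CC[C@@H](CC(=O)OC)C(=O)OC(=O)C(F)(F)F)c(OC)c(C(C)C)c1OC | intermediate
18 | methyl 2-[(2S)-6-isopropyl-5,7,8-trimethoxy-1-oxo-1,2,3,4-tetrahydronaphthalen-2-yl]acetate | COc1c(OC)c2c(c(OC)c1C(C)C)CC[C@@H](CC(=O)OC)C2=O | intermediate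
19 | methyl 2-[(2S)-6-isopropyl-5,7,8-trimethoxy-1-methylene-1,2,3,4-tetrahydronaphthalen-2-yl]acetate | COc1c(OC)c2c(c(OC)c1C(C)C)CC[C@@H](CC(=O)OC)C2=C | intermediate
20 | 5-bromopent-1-ene | C=CCCCBr | starting material
21 | lithium ester enolate of 19 | COc1c(OC)c2c(c(OC)c1C(C)C)CC[C@@H](C=C([O-])OC)C2=C.[Li+] | intermediate
22 | methyl 2-[(2S)-6-isopropyl-5,7,8-trimethoxy-1-methylene-1,2,3,4-tetrahydronaphthalen-2-yl]hept-6-enoate (both C4 epimers, C4 left undefined) | COc1c(OC)c2c(c(OC)c1C(C)C)CC[C@@H](C(CCCC=C)C(=O)OC)C2=C | intermediate
23 | methyl 11,12,14-trimethoxy-18-nor-1(10→20)-abeo-abieta-8,11,13,10(20)-tetraen-19-oate (5α-H; both C4 epimers, C4 left undefined) | COc1c(OC)c2c(c(OC)c1C(C)C)CC[C@@H]1C2=CCCCC1C(=O)OC | intermediate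
24 | iodomethane | CI | starting material
25 | lithium enolate of the cycloheptene ester 23 | COc1c(OC)c2c(c(OC)c1C(C)C)CC[C@@H]1C2=CCCCC1=C([O-])OC.[Li+] | intermediate
26 | methyl 11,12,14-trimethoxy-1(10→20)-abeo-abieta-8,11,13,10(20)-tetraen-19-oate (4α-methyl, 4β-ester, 5α-H) | COc1c(OC)c2c(c(OC)c1C(C)C)CC[C@@H]1C2=CCCC[C@]1(C)C(=O)OC | intermediate
27 | methyl 10β,20-epoxy-11,12,14-trimethoxy-1(10→20)-abeo-abieta-8,11,13-trien-19-oate, (10R,20R) epoxide | COc1c(OC)c2c(c(OC)c1C(C)C)CC[C@@H]1[C@@]23O[C@@H]3CCC[C@]1(C)C(=O)OC | intermediate
28 | methyl 11,12,14-trimethoxy-20-oxoabieta-8,11,13-trien-19-oate | COc1c(OC)c2c(c(OC)c1C(C)C)CC[C@@H]1[C@]2(C=O)CCC[C@]1(C)C(=O)OC | intermediate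
29 | methyl 20-hydroxy-11,12,14-trimethoxyabieta-8,11,13-trien-19-oate | COc1c(OC)c2c(c(OC)c1C(C)C)CC[C@@H]1[C@]2(CO)CCC[C@]1(C)C(=O)OC | intermediate
30 | 11,12,14-trimethoxyabieta-8,11,13-trien-19,20-olide | COc1c(OC)c2c(c(OC)c1C(C)C)CC[C@@H]1[C@]23CCC[C@]1(C)C(=O)OC3 | intermediate
31 | 11,12,14-trimethoxy-7-oxoabieta-8,11,13-trien-19,20-olide | COc1c(OC)c2c(c(OC)c1C(C)C)C(=O)C[C@@H]1[C@]23CCC[C@]1(C)C(=O)OC3 | intermediate
32 | 12-methoxy-7,11,14-trioxoabieta-8,12-dien-19,20-olide | COC=1C(=O)C2=C(C(=O)C=1C(C)C)C(=O)C[C@@H]1[C@]23CCC[C@]1(C)C(=O)OC3 | intermediate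
33 | 11,14-dihydroxy-12-methoxy-7-oxoabieta-8,11,13-trien-19,20-olide, (4S,5R,10R) | COc1c(O)c2c(c(O)c1C(C)C)C(=O)C[C@@H]1[C@]23CCC[C@]1(C)C(=O)OC3 | target

## Step count and least certain steps

Total step count: 18. Longest linear sequence: 18 steps, from 1 to 33; compounds 2, 6, 9, 12, 20 and 24 enter as purchased materials.

Step 14 (key step). The most likely failure is a competing 1,2-hydride shift from C20, which keeps the seven-membered ring and gives a C20 ketone. A second risk is full ionisation to a long-lived benzylic cation, which would lose the inversion at C10 and give the cis-fused epimer, or let the C19 ester carbonyl capture the cation. Both arise because the trimethoxyarene stabilises the C10 cation strongly.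

Step 13. The risk is poor facial selectivity: the chiral dioxirane has to deliver oxygen to the β face, and if the bias of the substrate (4α-methyl and H5 on the α face, ester and C6 on the β face) opposes the catalyst, the α-epoxide will form. The product is also an acid-labile, electron-rich benzylic epoxide that may open during isolation. Fallback, setting out from 26: N-bromosuccinimide in aqueous THF would add bromine to C20 from the more accessible α face and water to the benzylic C10 from the β face, giving the bromohydrin F1. K2CO3 in MeOH then closes the ring by displacement of bromide and returns to the route at 27, with the oxygen on the face opposite to electrophilic attack.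

Step 12. The risk is methylation on the wrong face of the enolate (syn to C6), which would give the C4 epimer, because the control comes only from the conformation of the bicyclic enolate. Incomplete enolisation of the hindered α-branched ester is a lesser risk. Fallback, setting out from 18, sets C4 on a cis-fused γ-lactone before the seven-membered ring exists:
- LiBH(s-Bu)3 reduction (hydride anti to the C5 side chain) and lactonisation would give the cis-fused lactone F2.
- LiN(i-Pr)2 and 24 would give the α-methyl lactone F3.
- A second enolisation and alkylation with 20 would give the quaternary lactone F4. Each electrophile enters on the convex face anti to C6, so the group introduced last, now the pentenyl chain, ends trans to C6 as required.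
- Saponification (KOH), oxidation of the hydroxy carboxylate (TEMPO, NaOCl) and esterification (24, K2CO3) would give the keto ester F5.
- Takai–Lombardo methylenation would give the diene ester F6, and ring-closing metathesis as in step 11 returns to the route at 26.

Step 11. The risk is slow ring closure at the hindered 1,1-disubstituted styrenyl alkene next to the C11 methoxy group, so that cross-metathesis oligomers build up. Ruthenium hydride migration of the exocyclic alkene into ring B would destroy C5. Fallback, setting out from 22: cleavage of both terminal alkenes (OsO4 catalyst, NaIO4) would regenerate the C10 ketone and turn C20 into an aldehyde, giving the keto aldehyde F7. An intramolecular McMurry coupling (TiCl3, Zn–Cu couple, DME, reflux, high dilution) would join C10 and C20 and return to the route at 23.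

Step 16. The risk is oxidation at the wrong site: hexavalent chromium may attack the electron-rich arene (premature quinone formation) or the isopropyl methine instead of C7. Fallback, setting out from 30: 2,3-dichloro-5,6-dicyano-1,4-benzoquinone in wet CH2Cl2 abstracts hydride from C7, the position para to the C12 methoxy group, and water captures the cation to give the 7-hydroxy lactone F8. Dess–Martin periodinane oxidises F8 and returns to the route at 31.

## Further compounds

F1 | step 13 | methyl 20α-bromo-10β-hydroxy-11,12,14-trimethoxy-1(10→20)-abeo-abieta-8,11,13-trien-19-oate (bromohydrin) | COc1c(OC)c2c(c(OC)c1C(C)C)CC[C@@H]1[C@]2(O)[C@@H](Br)CCC[C@]1(C)C(=O)OC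
F2 | step 12 | cis-fused γ-lactone of 2-(1-hydroxy-6-isopropyl-5,7,8-trimethoxy-1,2,3,4-tetrahydronaphthalen-2-yl)acetic acid | COc1c(OC)c2c(c(OC)c1C(C)C)CC[C@H]1CC(=O)O[C@H]12
F3 | step 12 | α-methyl derivative of lactone F2 (methyl trans to C6) | COc1c(OC)c2c(c(OC)c1C(C)C)CC[C@H]1[C@H](C)C(=O)O[C@H]12
F4 | step 12 | α-methyl-α-(pent-4-enyl) lactone (pentenyl trans to C6) | COc1c(OC)c2c(c(OC)c1C(C)C)CC[C@H]1[C@](C)(CCCC=C)C(=O)O[C@H]12
F5 | step 12 | methyl (2S)-2-[(2S)-6-isopropyl-5,7,8-trimethoxy-1-oxo-1,2,3,4-tetrahydronaphthalen-2-yl]-2-methylhept-6-enoate | COc1c(OC)c2c(c(OC)c1C(C)C)CC[C@@H]([C@](C)(CCCC=C)C(=O)OC)C2=O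
F6 | step 12 | methyl (2S)-2-[(2R)-6-isopropyl-5,7,8-trimethoxy-1-methylene-1,2,3,4-tetrahydronaphthalen-2-yl]-2-methylhept-6-enoate | COc1c(OC)c2c(c(OC)c1C(C)C)CC[C@@H]([C@](C)(CCCC=C)C(=O)OC)C2=C
F7 | step 11 | methyl 2-[(2S)-6-isopropyl-5,7,8-trimethoxy-1-oxo-1,2,3,4-tetrahydronaphthalen-2-yl]-6-oxohexanoate (both C4 epimers) | COc1c(OC)c2c(c(OC)c1C(C)C)CC[C@@H](C(CCCC=O)C(=O)OC)C2=O
F8 | step 16 | 7-hydroxy-11,12,14-trimethoxyabieta-8,11,13-trien-19,20-olide (C7 epimers) | COc1c(OC)c2c(c(OC)c1C(C)C)C(O)C[C@@H]1[C@]23CCC[C@]1(C)C(=O)OC3
A1 | alternative 1 | six-membered lactone joining C19 to O–C1, vinyl on C1, C20 benzyl ether (C4 left undefined) | COc1c(OC)c2c(c(OC)c1C(C)C)CC[C@H]1C(C)C(=O)O[C@H](C=C)[C@@]12COCc1ccccc1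
A2 | alternative 1 | 20-benzyloxy-11,12,14-trimethoxyabieta-1,8,11,13-tetraen-19-oic acid | COc1c(OC)c2c(c(OC)c1C(C)C)CC[C@@H]1[C@]2(COCc2ccccc2)C=CC[C@]1(C)C(=O)O
A3 | alternative 2 | 6-acyl-3-methoxy-2-pyrone tethered to a C10 alkynylboronate on the ring A lactone | COc1ccc(C(=O)C[C@@H]2[C@@]3(C#CB4OC(C)(C)C(C)(C)O4)CCC[C@]2(C)C(=O)OC3)oc1=O
A4 | alternative 2 | tetracyclic C11 pinacol boronate with C7 ketone, 12-methoxy group and 19,20-lactone | COc1c(B4OC(C)(C)C(C)(C)O4)c2c(cc1)C(=O)C[C@@H]1[C@]23CCC[C@]1(C)C(=O)OC3
A5 | alternative 3 | tert-butyl (S)-3-[(tert-butyldimethylsilyloxy)methyl]-1-methyl-2-vinylcyclohex-2-ene-1-carboxylate | C=CC1=C(CO[Si](C)(C)C(C)(C)C)CCC[C@]1(C)C(=O)OC(C)(C)C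
A6 | alternative 3 | 2-isopropyl-3-methoxy-1,4-benzoquinone | COC1=C(C(C)C)C(=O)C=CC1=O
A7 | alternative 3 | tricyclic 11,14-hydroquinone with C5=C6 alkene, C20 silyl ether and C19 tert-butyl ester | COc1c(O)c2c(c(O)c1C(C)C)CC=C1[C@]2(CO[Si](C)(C)C(C)(C)C)CCC[C@]1(C)C(=O)OC(C)(C)C
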